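**Analysis of the target**

Target 20 is a flavonol: a 4H-chromen-4-one (ring A the benzo ring, ring C the pyranone) with a 4-hydroxyphenyl ring B at C2, hydroxyl groups at C3, C5 and C7, and a 3-hydroxy-3-methylbutyl chain at C6. It has no stereocentre and no double-bond geometry, so the problem is one of regiochemistry and functional-group tolerance. Ring A is substituted everywhere except C8, and the chain must sit at C6 between the two phenolic oxygens and not at C8; late C-alkylation of a 5,7-dihydroxyflavone would not tell these positions apart. The tertiary alcohol lies between two phenols and would dehydrate or close to a 2,2-dimethylchroman under acid, and the free polyphenol is oxidised easily in base. All oxygens are therefore carried as benzyl ethers and released at the very end by neutral hydrogenolysis. The plan rests on one feature: O1 on C8a and the acyl carbon C4 on C4a are ortho to each other, and the C5 oxygen sits directly beside C4a. That is the pattern left behind when an oxygen nucleophile and an acyl electrophile add across the triple bond of a 3-alkoxy-substituted aryne, and a carboxylic acid supplies both in one molecule, so ring B, C2, C3 with its oxygen and C4 can arrive as a single cinnamic acid.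

**Retrosynthetic reasoning**

Target 20 is traced back to the pentabenzyl flavonol 19 by cutting the five benzyl–oxygen bonds. Hydrogenolysis is the only global deprotection that keeps acid away from the tertiary alcohol and its two phenol neighbours, and it removes aryl, enol and tertiary alkyl benzyl ethers alike.

Flavonol 19 is opened at O1–C2 and taken down by two hydrogens to the 2'-hydroxychalcone 17. The C3 oxygen is already present as the α-benzyloxy group, so no separate C3 oxidation is needed. The forward reaction has to close ring C by attack of the C8a phenol on Cβ and then introduce the C2=C3 double bond.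

Chalcone 17 is cut at the two bonds that tie the side chain to adjacent ring carbons: C8a–O1 and C4a–C4. This leads to the aryne released from silyl triflate 12 and to cinnamic acid 16. The cut is made here because it joins a complete ring A to a complete C3–ring B unit in one step under basic, fluoride-driven conditions. A Friedel–Crafts acylation of phenol 8 would form only C4a–C4 and would need Lewis acid that the tertiary ether would not survive. The forward reaction must add the carboxylate oxygen to the carbon that becomes C8a and transfer the acyl group to C4a.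

Acid 16 is cut at its Cα=Cβ bond into aldehyde 13 and ester 14 (aldol condensation followed by saponification, through ester 15). The C3 oxygen comes in already benzylated with 14.

Silyl triflate 12 is traced to bromophenol 9 (through silyl ether 10 and phenoxide 11) and then to phenol 8. Bromine is the placeholder for silicon. The two open ring positions of 8 are equivalent, so bromination raises no regiochemical question.

Phenol 8 is cut at the aryl–CH2 bond into bromophenol 4 and the alkylborane 7, made from alkene 6 and ultimately alcohol 5. The bromine of 4 fixes the chain between the two ether oxygens, a position that electrophilic substitution on the trioxygenated ring would not select.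

Bromophenol 4 is traced through carbinol 3 and ester 2 to the commercial acid 1. The carboxyl carbon is exchanged for the phenol oxygen by a hydroperoxide rearrangement. A formyl-to-hydroxyl (Dakin) oxidation was not adopted: both ring oxygens are meta to C1, so hydride rather than aryl migration would be expected. The exchange is placed before the coupling so that no acid-labile tertiary ether is present when acid and peroxide are used.

**Alternatives that were turned down**

Alternative 1: Ring A is cut at C4a–C5, C5–C6, C7–C8 and C8–C8a. The pieces are 5-(benzyloxy)-6-[4-(benzyloxy)phenyl]-2-(2-diazoacetyl)-4H-pyran-4-one A1, which holds rings B and C complete, and the siloxyalkyne {[5-(benzyloxy)-5-methylhex-1-yn-1-yl]oxy}tri(propan-2-yl)silane A2.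
- Forward reaction: the step that carries this plan is a Wolff rearrangement of A1 to a ketene, which adds to A2 in a [2+2] sense. The four-membered adduct opens (4π) and recloses (6π) onto the pyranone double bond, and the product is 3-(benzyloxy)-2-[4-(benzyloxy)phenyl]-6-[3-(benzyloxy)-3-methylbutyl]-5-hydroxy-7-[(triisopropylsilyl)oxy]-4H-chromen-4-one A3. Desilylation and hydrogenolysis of A3 would complete the synthesis.
- For: four carbon–carbon bonds form in one step. The polarity of the ynol ether A2 fixes the C5-hydroxyl, C6-alkyl, C7-silyloxy pattern of A3. Compound A3 is already at the flavone oxidation level, with the C5 hydroxyl free. On bond count and on avoiding a dehydrogenation this plan is stronger than the chosen route.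
- Against: A1 would need several steps of its own (O-benzylation, oxidation of a side chain, arylation next to the ring oxygen, diazoketone formation), and A2 needs an ester homologation sequence. The alkene that must take part in the 6π closure on the way to A3 is the C=C of a 4-pyranone, a delocalised vinylogous ester that resists being drawn into a dienylketene. The 2-aryl-4-pyranone chromophore of A1 absorbs where the Wolff step is driven.
- Comparison: the benzannulation to A3 is untested on this substrate class, and the route would be about as long or longer. The chosen route offers instead precursors made by routine reactions and a decisive step whose bond polarity is unambiguous.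

Alternative 2: Ring A is cut at C4a–C5 and C8–C8a. The pieces are the diene 1-(benzyloxy)-2-[3-(benzyloxy)-3-methylbutyl]-1,3-bis[(trimethylsilyl)oxy]buta-1,3-diene A4 and the bromoynone 1-(benzyloxy)-4-bromobut-3-yn-2-one A5.
- Forward reaction: Diels–Alder addition of A4 to A5, followed by loss of silanol, aromatises the new ring and gives 2-(benzyloxy)-1-{2-(benzyloxy)-3-[3-(benzyloxy)-3-methylbutyl]-6-bromo-4-hydroxyphenyl}ethan-1-one A6.
- For: ring A is made from acyclic pieces, with the regiochemistry set by the polarised diene A4 and the ynone A5. The C5 and C7 oxygens of A6 come out differentiated without any protecting-group manoeuvre. That is a real advantage over the chosen route with its bromination, silylation and triflation.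
- Against: A6 still lacks O1, ring C and ring B. The C7 hydroxyl must be protected, ring B attached by a condensation, and C8a–O1 made by an Ullmann-type displacement of a hindered, electron-rich aryl bromide before any dehydrogenation. That is four or five steps after A6. A4 is a tetrasubstituted mixed ketene acetal whose C2 substituent disfavours the s-cis conformer and which hydrolyses easily. A5 is a sensitive haloalkyne.
- Comparison: the cycloaddition to A6 builds only ring A and leaves the chromenone for later. The chosen route forms C8a–O1 and C4a–C4 together, with ring B already attached.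

Alternative 3: Ring C is cut at C3–C4, giving the dialdehyde 4,6-bis(benzyloxy)-5-[3-(benzyloxy)-3-methylbutyl]-2-{1-[4-(benzyloxy)phenyl]-2-oxoethoxy}benzaldehyde A7.
- Forward reaction: under thiazolium carbene catalysis A7 should undergo an intramolecular crossed benzoin reaction that forms C3–C4 and closes ring C. The product is trans-5,7-bis(benzyloxy)-2-[4-(benzyloxy)phenyl]-6-[3-(benzyloxy)-3-methylbutyl]-3-hydroxy-2,3-dihydro-4H-chromen-4-one A8, formed as the racemate. Oxidation of A8 to the flavonol and hydrogenolysis would follow.
- For: the conditions are mild and metal-free, and the C3 oxygen arrives in A8 as a free hydroxyl. The arene of A7 could be derived from phenol 8 by ortho-formylation, without any aryne precursor. On mildness this plan is stronger than a CsF reaction at 125 °C.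
- Against: the carbene must form its acyl-anion equivalent at the aryl aldehyde of A7, which is hindered by two ortho oxygens and deactivated by three donor oxygens. Reaction through the aliphatic aldehyde would place the ketone at C3 and the hydroxyl at C4, a ring C isomer of A8. A7 carries an α-hydrogen activated by an aryl and an aryloxy group, so enolisation, self-aldol reaction and air oxidation threaten it. Its preparation needs a redox adjustment in the presence of the second aldehyde. Two stereocentres are made in A8 only to be destroyed.
- Comparison: the step count through A8 would be similar. The chosen route avoids the chemoselectivity question, because the carboxyl carbon can only be the electrophile, and it uses stable precursors.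

Key step: step 9

Remark on the chemistry: the double-bond geometry of acid 16 and chalcone 17 is drawn as Z, the expected thermodynamic isomer; it is erased when ring C is formed, so it does not affect the target.

**Route**

Step 1
Reactants: 1 4-bromo-3,5-dihydroxybenzoic acid
Product: 2 benzyl 3,5-bis(benzyloxy)-4-bromobenzoate
Conditions: BnBr (3.5 equiv), K2CO3, DMF, 60 °C
Reagents that add atoms: benzyl bromide, BrCc1ccccc1
Why: Williamson etherification of both phenols and alkylation of the carboxylate in one operation; the benzyl ester serves as the handle for the next step.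

Step 2
Reactants: 2 benzyl 3,5-bis(benzyloxy)-4-bromobenzoate
Product: 3 2-[3,5-bis(benzyloxy)-4-bromophenyl]propan-2-ol
Conditions: MeMgBr (3 equiv), THF, 0 °C to rt; aq. NH4Cl
Reagents that add atoms: methylmagnesium bromide, C[Mg]Br
Why: Double Grignard addition to the ester gives the tertiary benzylic alcohol; MeMgBr does not exchange with the aryl bromide under these conditions.

Step 3
Reactants: 3 2-[3,5-bis(benzyloxy)-4-bromophenyl]propan-2-ol
Product: 4 3,5-bis(benzyloxy)-4-bromophenol
Conditions: 50% aq. H2O2, BF3·OEt2, CH2Cl2, 0 °C to rt; aq. Na2SO3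
Reagents that add atoms: hydrogen peroxide, OO
Why: Hock-type hydroperoxide rearrangement: the cumyl cation is trapped by H2O2, the aryl group migrates to oxygen under acid, and the resulting hemiketal falls apart to the phenol and acetone. It is run before the side chain is attached so that no acid-labile tertiary ether is present.

Step 4
Reactants: 5 2-methylbut-3-en-2-ol
Product: 6 {[(2-methylbut-3-en-2-yl)oxy]methyl}benzene
Conditions: NaH, BnBr, n-Bu4NI (cat.), THF/DMF, 0 °C to 50 °C
Reagents that add atoms: benzyl bromide, BrCc1ccccc1
Why: Williamson benzylation of the tertiary alkoxide; iodide catalysis makes up for the hindered nucleophile.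

Step 5
Reactants: 6 {[(2-methylbut-3-en-2-yl)oxy]methyl}benzene; 4 3,5-bis(benzyloxy)-4-bromophenol
Product: 8 3,5-bis(benzyloxy)-4-[3-(benzyloxy)-3-methylbutyl]phenol, via B-alkyl-9-BBN borane 7 (not isolated)
Conditions: 9-BBN, THF, 0 °C to rt; then 4, Pd(OAc)2 (5 mol%), 2-dicyclohexylphosphino-2',6'-dimethoxybiphenyl (SPhos, 10 mol%), aq. K3PO4, THF, 70 °C
Reagents that add atoms: none
Why: 9-BBN hydroborates the terminal carbon of 6 (anti-Markovnikov, next to a quaternary centre), and the B-alkyl Suzuki–Miyaura coupling joins the primary alkyl group to the bromide. The electron-rich biarylphosphine is chosen for oxidative addition into a di-ortho-substituted, electron-rich aryl bromide, and the free phenol is carried as its phenoxide.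

Step 6
Reactants: 8 3,5-bis(benzyloxy)-4-[3-(benzyloxy)-3-methylbutyl]phenol
Product: 9 3,5-bis(benzyloxy)-4-[3-(benzyloxy)-3-methylbutyl]-2-bromophenol
Conditions: NBS (1.0 equiv), CH2Cl2, −78 °C to −40 °C
Reagents that add atoms: N-bromosuccinimide, O=C1CCC(=O)N1Br
Why: Electrophilic aromatic bromination; the two open positions are equivalent, each ortho to the hydroxyl and ortho or para to an ether oxygen, and the first bromine deactivates the ring enough for one equivalent at low temperature to stop at the monobromide.

Step 7
Reactants: 9 3,5-bis(benzyloxy)-4-[3-(benzyloxy)-3-methylbutyl]-2-bromophenol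
Product: 12 3,5-bis(benzyloxy)-4-[3-(benzyloxy)-3-methylbutyl]-2-(trimethylsilyl)phenyl trifluoromethanesulfonate, via aryl trimethylsilyl ether 10 (not isolated), via lithium 2-silylphenoxide 11 (not isolated)
Conditions: HMDS, THF, 65 °C, then evaporation; n-BuLi, THF, −78 °C; Tf2O, −78 °C to 0 °C
Reagents that add atoms: hexamethyldisilazane, C[Si](C)(C)N[Si](C)(C)C; trifluoromethanesulfonic anhydride, O=S(=O)(OS(=O)(=O)C(F)(F)F)C(F)(F)F
Why: Standard route to ortho-silylaryl triflates: O-silylation, bromine–lithium exchange and 1,3 O-to-C silyl migration (retro-Brook rearrangement) give the C-silyl phenoxide, which is triflated in the same flask. Exchange at −78 °C is much faster than deprotonation of the benzylic ethers.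

Step 8
Reactants: 13 4-(benzyloxy)benzaldehyde; 14 methyl 2-(benzyloxy)acetate
Product: 16 (Z)-2-(benzyloxy)-3-[4-(benzyloxy)phenyl]prop-2-enoic acid, via methyl ester 15 (not isolated)
Conditions: t-BuOK, THF, −10 °C to rt; then 2 M aq. NaOH, MeOH, 60 °C; HCl to pH 2; crystallisation
Reagents that add atoms: sodium hydroxide, [Na+].[OH-]
Why: Aldol condensation of the ester enolate with the non-enolisable aldehyde with E1cB loss of hydroxide, then saponification. The Z acid, with the aryl group trans to the carboxyl group, is the thermodynamically preferred isomer and should be purified by crystallisation.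

Step 9
Reactants: 12 3,5-bis(benzyloxy)-4-[3-(benzyloxy)-3-methylbutyl]-2-(trimethylsilyl)phenyl trifluoromethanesulfonate; 16 (Z)-2-(benzyloxy)-3-[4-(benzyloxy)phenyl]prop-2-enoic acid
Product: 17 (Z)-2-(benzyloxy)-3-[4-(benzyloxy)phenyl]-1-{2,4-bis(benzyloxy)-3-[3-(benzyloxy)-3-methylbutyl]-6-hydroxyphenyl}prop-2-en-1-one
Conditions: 16 (1.5 equiv), CsF (4 equiv), THF, 125 °C, sealed tube; aq. NH4Cl
Reagents that add atoms: none
Why: Fluoride removes the trimethylsilyl group of 12 and expels triflate, giving the aryne across the carbons that become C4a and C8a; the carboxylate of 16 adds through oxygen to the carbon remote from the flanking benzyloxy group (C8a), which places the aryl anion at C4a beside the inductively withdrawing C5 oxygen and keeps the nucleophile on the less hindered side. The aryl anion then attacks the neighbouring ester carbonyl through a four-membered transition state, and the strained alkoxide opens to the phenoxide of the ortho-hydroxyaryl ketone, so that C8a–O1 and C4a–C4 form in one operation. The closest known reaction type is the insertion of fluoride-generated arynes into the C–O bond of carboxylic acids, unsaturated acids included, with CsF in hot THF. No ring of the target closes here and no stereocentre is formed; the Z geometry of 16 should carry over. Two selectivities are needed: the regiochemistry of addition, which the single alkoxy group beside the triple bond secures, and acyl transfer in preference to protonation of the aryl anion, which is favoured by the fully deprotonated acid, the high temperature and the slow release of aryne by sparingly soluble CsF. The acid is used in excess so that the product phenoxide does not compete for aryne. Any material that cyclises further under the basic conditions converges in step 10.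

Step 10
Reactants: 17 (Z)-2-(benzyloxy)-3-[4-(benzyloxy)phenyl]-1-{2,4-bis(benzyloxy)-3-[3-(benzyloxy)-3-methylbutyl]-6-hydroxyphenyl}prop-2-en-1-one
Product: 19 3,5,7-tris(benzyloxy)-2-[4-(benzyloxy)phenyl]-6-[3-(benzyloxy)-3-methylbutyl]-4H-chromen-4-one, via 3-benzyloxyflavanone 18 (not isolated)
Conditions: I2 (10 mol%), DMSO, 120 °C
Reagents that add atoms: none
Why: Oxidative cyclisation of a 2'-hydroxychalcone to a flavone with catalytic iodine in DMSO: 6-endo oxa-Michael addition of the C8a phenol to Cβ gives 18, iodination at C3 and loss of HI introduce the C2=C3 double bond, and DMSO reoxidises HI to iodine. The C3 benzyloxy group stays in place, so the flavonol oxygen needs no separate introduction.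

Step 11
Reactants: 19 3,5,7-tris(benzyloxy)-2-[4-(benzyloxy)phenyl]-6-[3-(benzyloxy)-3-methylbutyl]-4H-chromen-4-one
Product: 20 3,5,7-trihydroxy-6-(3-hydroxy-3-methylbutyl)-2-(4-hydroxyphenyl)-4H-chromen-4-one
Conditions: H2 (1 atm), Pd(OH)2/C, THF/MeOH, rt
Reagents that add atoms: none
Why: Hydrogenolysis should remove the three aryl benzyl ethers, the C3 enol benzyl ether and the tertiary alkyl benzyl ether under neutral conditions. No acid is present, so the tertiary alcohol should neither dehydrate nor cyclise onto the neighbouring phenols.

**Compound list**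

1 | 4-bromo-3,5-dihydroxybenzoic acid | O=C(O)c1cc(O)c(Br)c(O)c1 | starting material
2 | benzyl 3,5-bis(benzyloxy)-4-bromobenzoate | O=C(OCc1ccccc1)c1cc(OCc2ccccc2)c(Br)c(OCc2ccccc2)c1 | intermediate
3 | 2-[3,5-bis(benzyloxy)-4-bromophenyl]propan-2-ol | CC(C)(O)c1cc(OCc2ccccc2)c(Br)c(OCc2ccccc2)c1 | intermediate
4 | 3,5-bis(benzyloxy)-4-bromophenol | Oc1cc(OCc2ccccc2)c(Br)c(OCc2ccccc2)c1 | intermediate
5 | 2-methylbut-3-en-2-ol | C=CC(C)(C)O | starting material
6 | {[(2-methylbut-3-en-2-yl)oxy]methyl}benzene | C=CC(C)(C)OCc1ccccc1 | intermediate
7 | 9-[3-(benzyloxy)-3-methylbutyl]-9-borabicyclo[3.3.1]nonane | CC(C)(CCB1C2CCCC1CCC2)OCc1ccccc1 | intermediate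
8 | 3,5-bis(benzyloxy)-4-[3-(benzyloxy)-3-methylbutyl]phenol | Oc1cc(OCc2ccccc2)c(CCC(C)(C)OCc2ccccc2)c(OCc2ccccc2)c1 | intermediate
9 | 3,5-bis(benzyloxy)-4-[3-(benzyloxy)-3-methylbutyl]-2-bromophenol | Oc1cc(OCc2ccccc2)c(CCC(C)(C)OCc2ccccc2)c(OCc2ccccc2)c1Br | intermediate
10 | {3,5-bis(benzyloxy)-4-[3-(benzyloxy)-3-methylbutyl]-2-bromophenoxy}trimethylsilane | C[Si](C)(C)Oc1cc(OCc2ccccc2)c(CCC(C)(C)OCc2ccccc2)c(OCc2ccccc2)c1Br | intermediate
11 | lithium 3,5-bis(benzyloxy)-4-[3-(benzyloxy)-3-methylbutyl]-2-(trimethylsilyl)phenoxide | [Li+].[O-]c1cc(OCc2ccccc2)c(CCC(C)(C)OCc2ccccc2)c(OCc2ccccc2)c1[Si](C)(C)C | intermediate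
12 | 3,5-bis(benzyloxy)-4-[3-(benzyloxy)-3-methylbutyl]-2-(trimethylsilyl)phenyl trifluoromethanesulfonate | C[Si](C)(C)c1c(OS(=O)(=O)C(F)(F)F)cc(OCc2ccccc2)c(CCC(C)(C)OCc2ccccc2)c1OCc1ccccc1 | intermediate
13 | 4-(benzyloxy)benzaldehyde | O=Cc1ccc(OCc2ccccc2)cc1 | starting material
14 | methyl 2-(benzyloxy)acetate | COC(=O)COCc1ccccc1 | starting material
15 | methyl (Z)-2-(benzyloxy)-3-[4-(benzyloxy)phenyl]prop-2-enoate | COC(=O)/C(OCc1ccccc1)=C/c1ccc(OCc2ccccc2)cc1 | intermediate
16 | (Z)-2-(benzyloxy)-3-[4-(benzyloxy)phenyl]prop-2-enoic acid | OC(=O)/C(OCc1ccccc1)=C/c1ccc(OCc2ccccc2)cc1 | intermediate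
17 | (Z)-2-(benzyloxy)-3-[4-(benzyloxy)phenyl]-1-{2,4-bis(benzyloxy)-3-[3-(benzyloxy)-3-methylbutyl]-6-hydroxyphenyl}prop-2-en-1-one | O=C(/C(OCc1ccccc1)=C/c1ccc(OCc2ccccc2)cc1)c1c(O)cc(OCc2ccccc2)c(CCC(C)(C)OCc2ccccc2)c1OCc1ccccc1 | intermediate
18 | 3,5,7-tris(benzyloxy)-2-[4-(benzyloxy)phenyl]-6-[3-(benzyloxy)-3-methylbutyl]-2,3-dihydro-4H-chromen-4-one (racemic, mixture of diastereomers) | O=C1c2c(OCc3ccccc3)c(CCC(C)(C)OCc3ccccc3)c(OCc3ccccc3)cc2OC(c2ccc(OCc3ccccc3)cc2)C1OCc1ccccc1 | intermediate
19 | 3,5,7-tris(benzyloxy)-2-[4-(benzyloxy)phenyl]-6-[3-(benzyloxy)-3-methylbutyl]-4H-chromen-4-one | O=c1c(OCc2ccccc2)c(-c2ccc(OCc3ccccc3)cc2)oc2cc(OCc3ccccc3)c(CCC(C)(C)OCc3ccccc3)c(OCc3ccccc3)c12 | intermediate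
20 | 3,5,7-trihydroxy-6-(3-hydroxy-3-methylbutyl)-2-(4-hydroxyphenyl)-4H-chromen-4-one | CC(C)(O)CCc1c(O)cc2oc(-c3ccc(O)cc3)c(O)c(=O)c2c1O | target

**Step count and least certain steps**

Total: 11 steps. Longest linear sequence: 9 steps (steps 1, 2, 3, 5, 6, 7, 9, 10, 11).

Step 9 (key step). The most likely failure is quenching of the aryl anion before it reaches the carbonyl group. The anion can be protonated by a stray proton source, or can pull a proton from the benzylic CH2 of the neighbouring ether, and the result is simple O-arylation. Further arylation of the product phenoxide and sluggish aryne release from the crowded silyl triflate are lesser concerns. The fallback forms the same two bonds one after the other by known chemistry. It sets out from bromophenol 9 and acid 16, which are esterified (EDC·HCl, DMAP, CH2Cl2) to 3,5-bis(benzyloxy)-4-[3-(benzyloxy)-3-methylbutyl]-2-bromophenyl (Z)-2-(benzyloxy)-3-[4-(benzyloxy)phenyl]prop-2-enoate F1. Bromine–lithium exchange (n-BuLi, THF, −100 °C) then triggers the anionic 1,3 O-to-C acyl shift of the ortho-lithiated aryl ester, and the route is rejoined at chalcone 17.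

Step 3. The cumyl cation may alkylate the electron-rich ring of another molecule or lose a proton to a styrene that dimerises, and the Lewis acid may begin to cleave benzyl ethers. The fallback sets out from ester 2. It is converted (MeNH(OMe)·HCl, i-PrMgCl, THF, −20 °C) into 3,5-bis(benzyloxy)-4-bromo-N-methoxy-N-methylbenzamide F2, which with MeMgBr gives 1-[3,5-bis(benzyloxy)-4-bromophenyl]ethan-1-one F3. Baeyer–Villiger oxidation (mCPBA, CH2Cl2), in which the aryl group migrates in preference to methyl, gives 3,5-bis(benzyloxy)-4-bromophenyl acetate F4. Methanolysis (K2CO3, MeOH) returns to bromophenol 4.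

Step 5. Oxidative addition into a bromide flanked by two ether groups, on a ring made still more electron-rich by the phenoxide, may be slow enough for protodeboronation or β-hydride elimination of the alkyl group to take over. The fallback sets out from bromophenol 4, which is masked (i-Pr3SiCl, imidazole, DMF) as [3,5-bis(benzyloxy)-4-bromophenoxy]tri(propan-2-yl)silane F5. Coupling with borane 7 under the same catalyst gives {3,5-bis(benzyloxy)-4-[3-(benzyloxy)-3-methylbutyl]phenoxy}tri(propan-2-yl)silane F6, and desilylation (n-Bu4NF, THF) returns to phenol 8.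

Step 10. HI formed in the iodine cycle at 120 °C may ionise the tertiary benzyl ether and lead to elimination in the side chain, and closure may stall because Cβ of an α-alkoxy enone is a weak Michael acceptor. The fallback sets out from chalcone 17 and separates the two events: closure under mild base (NaOAc, EtOH, reflux) to isolated flavanone 18, then dehydrogenation with DDQ (dioxane, reflux) to flavone 19, with no acid present.

**Further compounds**

F1 | step 9 | 3,5-bis(benzyloxy)-4-[3-(benzyloxy)-3-methylbutyl]-2-bromophenyl (Z)-2-(benzyloxy)-3-[4-(benzyloxy)phenyl]prop-2-enoate | O=C(Oc1cc(OCc2ccccc2)c(CCC(C)(C)OCc2ccccc2)c(OCc2ccccc2)c1Br)/C(OCc1ccccc1)=C/c1ccc(OCc2ccccc2)cc1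
F2 | step 3 | 3,5-bis(benzyloxy)-4-bromo-N-methoxy-N-methylbenzamide | CON(C)C(=O)c1cc(OCc2ccccc2)c(Br)c(OCc2ccccc2)c1
F3 | step 3 | 1-[3,5-bis(benzyloxy)-4-bromophenyl]ethan-1-one | CC(=O)c1cc(OCc2ccccc2)c(Br)c(OCc2ccccc2)c1
F4 | step 3 | 3,5-bis(benzyloxy)-4-bromophenyl acetate | CC(=O)Oc1cc(OCc2ccccc2)c(Br)c(OCc2ccccc2)c1
F5 | step 5 | [3,5-bis(benzyloxy)-4-bromophenoxy]tri(propan-2-yl)silane | CC(C)[Si](Oc1cc(OCc2ccccc2)c(Br)c(OCc2ccccc2)c1)(C(C)C)C(C)C
F6 | step 5 | {3,5-bis(benzyloxy)-4-[3-(benzyloxy)-3-methylbutyl]phenoxy}tri(propan-2-yl)silane | CC(C)[Si](Oc1cc(OCc2ccccc2)c(CCC(C)(C)OCc2ccccc2)c(OCc2ccccc2)c1)(C(C)C)C(C)C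
F0 | step 10 | none | none
A1 | alternative 1 | 5-(benzyloxy)-6-[4-(benzyloxy)phenyl]-2-(2-diazoacetyl)-4H-pyran-4-one | [N-]=[N+]=CC(=O)c1cc(=O)c(OCc2ccccc2)c(-c2ccc(OCc3ccccc3)cc2)o1
A2 | alternative 1 | {[5-(benzyloxy)-5-methylhex-1-yn-1-yl]oxy}tri(propan-2-yl)silane | CC(C)[Si](OC#CCCC(C)(C)OCc1ccccc1)(C(C)C)C(C)C
A3 | alternative 1 | 3-(benzyloxy)-2-[4-(benzyloxy)phenyl]-6-[3-(benzyloxy)-3-methylbutyl]-5-hydroxy-7-[(triisopropylsilyl)oxy]-4H-chromen-4-one | CC(C)[Si](Oc1cc2oc(-c3ccc(OCc4ccccc4)cc3)c(OCc3ccccc3)c(=O)c2c(O)c1CCC(C)(C)OCc1ccccc1)(C(C)C)C(C)C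
A4 | alternative 2 | 1-(benzyloxy)-2-[3-(benzyloxy)-3-methylbutyl]-1,3-bis[(trimethylsilyl)oxy]buta-1,3-diene | C=C(O[Si](C)(C)C)C(CCC(C)(C)OCc1ccccc1)=C(OCc1ccccc1)O[Si](C)(C)C
A5 | alternative 2 | 1-(benzyloxy)-4-bromobut-3-yn-2-one | O=C(COCc1ccccc1)C#CBr
A6 | alternative 2 | 2-(benzyloxy)-1-{2-(benzyloxy)-3-[3-(benzyloxy)-3-methylbutyl]-6-bromo-4-hydroxyphenyl}ethan-1-one | O=C(COCc1ccccc1)c1c(Br)cc(O)c(CCC(C)(C)OCc2ccccc2)c1OCc1ccccc1
A7 | alternative 3 | 4,6-bis(benzyloxy)-5-[3-(benzyloxy)-3-methylbutyl]-2-{1-[4-(benzyloxy)phenyl]-2-oxoethoxy}benzaldehyde (racemic) | O=Cc1c(OC(C=O)c2ccc(OCc3ccccc3)cc2)cc(OCc2ccccc2)c(CCC(C)(C)OCc2ccccc2)c1OCc1ccccc1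
A8 | alternative 3 | trans-5,7-bis(benzyloxy)-2-[4-(benzyloxy)phenyl]-6-[3-(benzyloxy)-3-methylbutyl]-3-hydroxy-2,3-dihydro-4H-chromen-4-one (racemic; the 2R,3R enantiomer is drawn) | O=C1c2c(OCc3ccccc3)c(CCC(C)(C)OCc3ccccc3)c(OCc3ccccc3)cc2O[C@H](c2ccc(OCc3ccccc3)cc2)[C@H]1O
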